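## Structural features

The target is a flavone: a 4-pyranone (ring C) fused to a benzene ring (ring A) through C4a–C8a, with a 4-hydroxyphenyl group (ring B) on C2 through the C2–C1' bond. Ring A carries oxygen at C5 and C7. O5–H is hydrogen-bonded to the C4 carbonyl, O7 bears the sulfate monoester, and O4' on ring B is a free phenol. The molecule is flat and achiral, so there are no stereocentres, adjacent or otherwise. The fragile groups are the aryl O–SO3H monoester, which is hydrolysed by acid and would not survive a Lewis acid such as BBr3, and the pyranone ring, whose C2 can be attacked by hydroxide or alkoxide with ring opening. The real difficulty is regiochemistry at oxygen: O7–H and O4'–H are both unhindered phenols of similar acidity, and only O7 may be sulfated. The key step exploits the substitution of ring B: besides C1', its only substituted carbon is C4', para to C1'. A 1-methoxy-3-silyloxybutadiene supplies C3'–C6' with the C4' oxygen, and a terminal alkyne supplies C1' and C2'. Because that oxygen arrives silylated while ring A is benzylated, the same step also separates O4' from O7.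

## Logic of the disconnections

**12 back to 10.** The O7–S bond of 12 is cut, together with the O4'–Si bond that the forward step breaks. The sulfate is the most acid-sensitive group, so it goes on in the last operation and no acidic deprotection follows it. In 10 only O7–H can react: O5–H is held by the C4 carbonyl and O4' is silylated. The forward step must sulfate without disturbing the silyl ether (through 11) and then remove silicon with fluoride, to which the sulfate anion is inert.

**10 back to 9.** The two benzyl C–O bonds on ring A are cut. Benzyl replaces methyl because it leaves by neutral hydrogenolysis, which an aryl silyl ether tolerates. A 7-methyl ether of a flavone is the slowest of the ring ethers to cleave, and forcing BBr3 would free every oxygen at once, leaving the O7/O4' choice to a small acidity difference. The demand is that the C2=C3 bond and the Si–O bond survive hydrogenolysis, hence a non-alcoholic solvent and balloon pressure.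

**9 back to 6 and 7.** Ring B is opened at C2'–C3' and C1'–C6', and the methanol lost on aromatisation is restored, which passes through 8. This replaces an aryl–heteroaryl bond construction by the assembly of a whole ring from two small pieces, with no stereochemistry to set. Two changes to the partners improve the design without moving the cut. Compound 7 carries tert-butyldimethylsilyl rather than trimethylsilyl, so the C4' oxygen emerges protected. Compound 6 carries benzyl ethers, so even if silicon were lost, the exposed oxygen would still be the only free hydroxyl. The forward step needs para regiochemistry and enough dienophilicity in an alkyne that is activated only through C2=C3.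

**6 back to 5.** The terminal alkyne carbon is removed, a one-carbon homologation of an aldehyde. The aldehyde is non-enolisable, which suits a diazophosphonate anion. The demand is a medium free of alcohol, because both the pyranone and the conjugated alkyne accept nucleophiles.

**5 back to 4.** The formyl group is masked as its diethyl acetal (two C–O bonds). The acetal is the stable form for storage, and the reactive aldehyde is released only when needed. The demand is hydrolysis of an electron-poor acetal under acid mild enough for the benzyl ethers.

**4 back to 1 and 2.** Ring C is cut at C2–C3 and O1–C2, through 3. Compound 2 brings C2 and its side-chain carbon already at the aldehyde oxidation level, so no reduction–oxidation sequence on an ester is needed. The demands are a Claisen condensation at a di-ortho-substituted ketone and a cyclodehydration that keeps the acetal.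

## Other disconnections considered

**Alternative 1:** The cut is the C4a–C5 bond of ring A. It unfolds that ring into a β-keto ester chain on C8a of a preformed 2-aryl-4-pyranone, methyl 4-[6-(4-benzyloxyphenyl)-4-oxo-4H-pyran-2-yl]-3-oxobutanoate (A2).
- Forward step: Mg(OMe)2 in methanol would turn A2 into a chelated dienolate. The ring carbon destined to be C4a would acylate onto the ester carbonyl in a 6-exo-trig Claisen closure, and enolisation would give 2-(4-benzyloxyphenyl)-5,7-dihydroxychromen-4-one (A1).
- In favour: A1 has exactly the oxygen pattern the end game wants (O5–H chelated, O7–H free, O4' benzylated). Sulfation and a neutral hydrogenolysis would finish in two steps. This equals the chosen plan in count and is better in simplicity, since no deprotection stands between key step and sulfation.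
- Against: A2 is a sensitive polycarbonyl compound that needs several steps, including C-acylation of a 6-methylpyranone anion. In the key step, Claisen acylation at C4a must win over aldol closure and over methoxide opening of the pyranone. Only one skeletal bond is formed.
- Comparison: the structural fit at oxygen is better. The mechanism is a chelation-dependent choice among enolate pathways, where the chosen cycloaddition has its regiochemistry set by polarisation. The longer approach to A2 should make the total step count higher.

**Alternative 2:** Three bonds of ring A are cut (C5–C6, C7–C8, C4a–C5), giving 2-(2-diazoacetyl)-6-(4-methoxyphenyl)-4H-pyran-4-one (A4) and ethoxyacetylene (A5).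
- Forward step: irradiation of A4 would cause Wolff rearrangement to a pyranylketene. A [2+2] addition of A5, 4π opening of the cyclobutenone, 6π closure of the dienylketene and tautomerisation would give 7-ethoxy-5-hydroxy-2-(4-methoxyphenyl)chromen-4-one (A3).
- In favour: it is convergent and forms three bonds against two in the chosen key step. It is better than the chosen plan in that O5 and O7 emerge already different from each other.
- Against: the distinction that matters is O7 versus O4', and A3 has robust alkyl ethers on both. Cleaving both with BBr3 would give apigenin (A6), whose sulfation must choose between two free phenols. A silyloxy- or benzyloxyalkyne in place of A5 would be needed to repair this. The pyranone chromophore may compete photochemically with the diazo group, A4 needs diazomethane, and A5 is volatile and costly.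
- Comparison: equal or better in convergence and bonds formed, and similar in length up to the key step. It is weaker at the end, because it delivers no usable O7/O4' distinction. Mechanistically it is a photochemical cascade through ketenes against a single thermal cycloaddition.

**Alternative 3:** Ring C is cut at C4a–C4, C4–C3 and O1–C2, giving 2-iodo-3,5-dimethoxyphenol (A8), 4-ethynylanisole (A9) and carbon monoxide (A10).
- Forward step: under PdCl2(PPh3)2 in an amine, oxidative addition into the C–I bond of A8, insertion of A10 and coupling with A9 would give an o-hydroxyaryl ynone. This would close by 6-endo oxa-Michael addition to 5,7-dimethoxy-2-(4-methoxyphenyl)chromen-4-one (A7).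
- In favour: it is the shortest entry to the flavone skeleton, with three bonds and one ring from three simple pieces in one operation. On step economy up to the flavone it is clearly better than the chosen plan.
- Against: A7 has three identical methyl ethers, so the only way forward is exhaustive demethylation to A6 and a sulfation that must tell O7–H from O4'–H by acidity alone. The main difficulty of the target stays unsolved. A8 needs a regioselective iodination, its C–I bond is flanked by two ortho substituents on an electron-rich ring, 5-exo closure competes with the 6-endo mode, and A10 is a toxic gas.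
- Comparison: an organometallic three-component cascade against a thermal cycloaddition, and shorter by about two steps. It offers no oxygen differentiation unless the protecting groups are redesigned. The chosen plan spends those steps to make the sulfation unambiguous.

Key step: step 4

Assumption: the sulfate monoester is written in its acid form; it would be kept as the potassium salt and released as the acid by brief cold acidification at the end, because aryl hydrogen sulfates hydrolyse under acid catalysis.

## Route

Step 1
Reactants: 1 1-[2,4-bis(benzyloxy)-6-hydroxyphenyl]ethan-1-one; 2 ethyl diethoxyacetate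
Product: 4 5,7-bis(benzyloxy)-2-(diethoxymethyl)-4H-chromen-4-one, via diketone 3 (not isolated)
Conditions: NaH (3.5 equiv), THF, 0 → 65 °C; AcOH; then H2SO4 (cat.), EtOH, 60 °C
Reagents that add atoms: none
Why: Claisen condensation of the phenoxide–enolate dianion of 1 with the activated α,α-dialkoxy ester, then acid-catalysed cyclodehydration of the o-hydroxyaryl 1,3-diketone to the chromone. Ethanol as solvent keeps the side chain as its diethyl acetal, and benzyl ethers tolerate catalytic acid.

Step 2
Reactants: 4 5,7-bis(benzyloxy)-2-(diethoxymethyl)-4H-chromen-4-one
Product: 5 5,7-bis(benzyloxy)-4-oxo-4H-chromene-2-carbaldehyde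
Conditions: 2 M HCl (aq)–THF, 50 °C; azeotropic drying (toluene)
Reagents that add atoms: water, SMILES O
Why: Acid-catalysed acetal hydrolysis; dilute aqueous acid should not cleave benzyl aryl ethers. The non-enolisable aldehyde, dried free of its hydrate, is used at once.

Step 3
Reactants: 5 5,7-bis(benzyloxy)-4-oxo-4H-chromene-2-carbaldehyde
Product: 6 5,7-bis(benzyloxy)-2-ethynyl-4H-chromen-4-one
Conditions: dimethyl (1-diazo-2-oxopropyl)phosphonate, NaOMe (1.0 equiv), THF, −78 °C; then 5, −78 °C → rt
Reagents that add atoms: dimethyl (1-diazo-2-oxopropyl)phosphonate, SMILES CC(=O)C(=[N+]=[N-])P(=O)(OC)OC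
Why: Seyferth–Gilbert homologation: the diazomethylphosphonate anion, released from the Ohira–Bestmann reagent by methoxide deacylation, adds to the aldehyde, Horner–Wadsworth–Emmons elimination gives a diazoalkene, and loss of N2 with 1,2-hydrogen shift gives the terminal alkyne. Working in THF with one equivalent of methoxide keeps alcohol away from the electrophilic pyranone and the conjugated alkyne.

Step 4
Reactants: 6 5,7-bis(benzyloxy)-2-ethynyl-4H-chromen-4-one; 7 (E)-3-(tert-butyldimethylsilyloxy)-1-methoxybuta-1,3-diene
Product: 9 5,7-bis(benzyloxy)-2-[4-(tert-butyldimethylsilyloxy)phenyl]-4H-chromen-4-one, via methoxycyclohexadiene cycloadduct 8 (not isolated)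
Conditions: 7 (3 equiv), toluene, 120 °C, sealed tube; then pyridinium p-toluenesulfonate (cat.), CH2Cl2, 25 °C
Reagents that add atoms: none
Why: A thermal, normal-electron-demand Diels–Alder reaction between the electron-rich diene 7 and the acceptor-substituted alkyne of 6, concerted but asynchronous, followed by 1,4-elimination of methanol from 8; the closest known reaction type is the benzannulation of 1-alkoxy-3-silyloxybutadienes with ynones and propiolates to give para-oxygenated arenes. The alkyne is the γ,δ-unit of the C4=O/C3=C2/C≡C acceptor chain, so its terminal (δ) carbon has the larger LUMO coefficient and bonds first to the CH2 terminus of 7 (C2'–C3'), while the methoxy-bearing carbon closes onto the inner alkyne carbon (C1'–C6'). Ring B, a six-membered carbocycle, is closed by the cycloaddition itself, both bonds being made suprafacially in one pericyclic event. The only stereocentre created, C6' of 8, forms as a racemate and is erased when methanol leaves, so no stereocontrol is needed. The step needs regioselectivity (oxygen para, not meta, to C1') and chemoselectivity (alkyne rather than C2=C3 or the C4 carbonyl); the first follows from the matched polarisation of both partners, the second from C2=C3 being a trisubstituted part of the pyranone and from the absence of any Lewis acid that could activate C4=O. Under mild anhydrous acid the doubly allylic methoxy group of 8 ionises to a cation stabilised by the silyloxy group, and loss of the C3' proton gives the arene with the bulky silyl group still on oxygen. The benzyl ethers are inert to heat and to pyridinium p-toluenesulfonate.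

Step 5
Reactants: 9 5,7-bis(benzyloxy)-2-[4-(tert-butyldimethylsilyloxy)phenyl]-4H-chromen-4-one
Product: 10 2-[4-(tert-butyldimethylsilyloxy)phenyl]-5,7-dihydroxy-4H-chromen-4-one
Conditions: H2 (1 atm), Pd/C (10 wt%), EtOAc–THF, 25 °C
Reagents that add atoms: none
Why: Catalytic hydrogenolysis of benzyl aryl ethers. At balloon pressure in a non-alcoholic solvent, with monitoring, the aryl silyl ether and the flavone C2=C3 bond should be left intact.

Step 6
Reactants: 10 2-[4-(tert-butyldimethylsilyloxy)phenyl]-5,7-dihydroxy-4H-chromen-4-one
Product: 12 5-hydroxy-2-(4-hydroxyphenyl)-4-oxo-4H-chromen-7-yl hydrogen sulfate (apigenin 7-sulfate), via pyridinium silyl ether sulfate 11 (not isolated)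
Conditions: SO3·pyridine (1.5 equiv), pyridine, 25 °C; then KF, MeOH–H2O, 25 °C; then 1 M HCl to pH 2, 0 °C, C18 desalting, freeze-drying
Reagents that add atoms: sulfur trioxide–pyridine complex, SMILES O=S(=O)([O-])[n+]1ccccc1
Why: O-sulfation of a phenol by an amine–sulfur trioxide complex: O7–H is the only reactive hydroxyl of 10, since O5–H is locked in the hydrogen bond to C4=O and O4' is silylated. Fluoride then cleaves the aryl silyl ether without touching the sulfate monoester anion, and brief cold acidification gives the acid form.

## Compound list

1 | 1-[2,4-bis(benzyloxy)-6-hydroxyphenyl]ethan-1-one (2'-hydroxy-4',6'-bis(benzyloxy)acetophenone) | CC(=O)c1c(O)cc(OCc2ccccc2)cc1OCc1ccccc1 | starting material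
2 | ethyl diethoxyacetate | CCOC(=O)C(OCC)OCC | starting material
3 | 1-[2,4-bis(benzyloxy)-6-hydroxyphenyl]-4,4-diethoxybutane-1,3-dione | CCOC(OCC)C(=O)CC(=O)c1c(O)cc(OCc2ccccc2)cc1OCc1ccccc1 | intermediate (not isolated)
4 | 5,7-bis(benzyloxy)-2-(diethoxymethyl)-4H-chromen-4-one | CCOC(OCC)c1cc(=O)c2c(OCc3ccccc3)cc(OCc3ccccc3)cc2o1 | intermediate
5 | 5,7-bis(benzyloxy)-4-oxo-4H-chromene-2-carbaldehyde | O=Cc1cc(=O)c2c(OCc3ccccc3)cc(OCc3ccccc3)cc2o1 | intermediate
6 | 5,7-bis(benzyloxy)-2-ethynyl-4H-chromen-4-one | C#Cc1cc(=O)c2c(OCc3ccccc3)cc(OCc3ccccc3)cc2o1 | intermediate
7 | (E)-3-(tert-butyldimethylsilyloxy)-1-methoxybuta-1,3-diene | CO/C=C/C(=C)O[Si](C)(C)C(C)(C)C | starting material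
8 | 5,7-bis(benzyloxy)-2-[4-(tert-butyldimethylsilyloxy)-6-methoxycyclohexa-1,4-dien-1-yl]-4H-chromen-4-one (racemic) | COC1C=C(O[Si](C)(C)C(C)(C)C)CC=C1c1cc(=O)c2c(OCc3ccccc3)cc(OCc3ccccc3)cc2o1 | intermediate (not isolated)
9 | 5,7-bis(benzyloxy)-2-[4-(tert-butyldimethylsilyloxy)phenyl]-4H-chromen-4-one | CC(C)(C)[Si](C)(C)Oc1ccc(cc1)-c1cc(=O)c2c(OCc3ccccc3)cc(OCc3ccccc3)cc2o1 | intermediate
10 | 2-[4-(tert-butyldimethylsilyloxy)phenyl]-5,7-dihydroxy-4H-chromen-4-one | CC(C)(C)[Si](C)(C)Oc1ccc(cc1)-c1cc(=O)c2c(O)cc(O)cc2o1 | intermediate
11 | pyridinium 2-[4-(tert-butyldimethylsilyloxy)phenyl]-5-hydroxy-4-oxo-4H-chromen-7-yl sulfate | CC(C)(C)[Si](C)(C)Oc1ccc(cc1)-c1cc(=O)c2c(O)cc(OS(=O)(=O)[O-])cc2o1.c1cc[nH+]cc1 | intermediate (not isolated)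
12 | 5-hydroxy-2-(4-hydroxyphenyl)-4-oxo-4H-chromen-7-yl hydrogen sulfate (apigenin 7-sulfate) | O=c1cc(-c2ccc(O)cc2)oc2cc(OS(=O)(=O)O)cc(O)c12 | target

## Step count and least certain steps

Total step count: 6. Longest linear sequence: 6 steps (1 → 4 → 5 → 6 → 9 → 10 → 12).

**Step 4 (key step).** The cycloaddition may be too slow, because the alkyne is activated only through the C2=C3 bond and the ring oxygen donates into that acceptor. Thermal decomposition or adventitious hydrolysis of 7 could then outrun the addition. The fallback abandons the cycloaddition and closes ring C last. Starting again from 1, the dianion (LiN(SiMe3)2, THF, −78 °C) would be C-acylated with 4-(tert-butyldimethylsilyloxy)benzoyl chloride to give 1-[2,4-bis(benzyloxy)-6-hydroxyphenyl]-3-[4-(tert-butyldimethylsilyloxy)phenyl]propane-1,3-dione F1. Cyclodehydration (p-toluenesulfonic acid, cat., toluene, 80 °C) would return to the route at 9.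

**Step 3.** Methoxide or the phosphonate anion may attack C2 of the electron-poor pyranone with ring opening, or the diazo reagent may add across the newly formed conjugated alkyne, in place of clean olefination and rearrangement. The fallback sets out from 5. Stork–Zhao olefination with the ylide from (iodomethyl)triphenylphosphonium iodide and NaN(SiMe3)2 (THF, −78 °C) would give 5,7-bis(benzyloxy)-2-[(Z)-2-iodoethenyl]-4H-chromen-4-one F2. Anti elimination of hydrogen iodide with 1,8-diazabicyclo[5.4.0]undec-7-ene (THF, 25 °C) would rejoin the route at 6.

**Step 2.** The acetal, deactivated by the electron-poor heterocycle, may resist hydrolysis until the acid is strong enough to start cleaving the benzyl ether at O5, which the neighbouring carbonyl activates. The fallback reaches the aldehyde by the ester oxidation level instead, starting from 1.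
- Claisen condensation with diethyl oxalate (NaOEt, EtOH) would give ethyl 4-[2,4-bis(benzyloxy)-6-hydroxyphenyl]-2,4-dioxobutanoate F3.
- Acid cyclodehydration (H2SO4 cat., EtOH) would give ethyl 5,7-bis(benzyloxy)-4-oxo-4H-chromene-2-carboxylate F4.
- Chemoselective reduction of the activated ester (NaBH4, MeOH–THF, 0 °C) would give 5,7-bis(benzyloxy)-2-(hydroxymethyl)-4H-chromen-4-one F5.
- Oxidation with MnO2 (CH2Cl2, 25 °C) would return to the route at 5.

**Step 6.** The silyl group may migrate between phenolic oxygens, or be lost early in the basic medium, which would open O4' to sulfation. The monoester may also hydrolyse during acidification and isolation of an ionic product. The fallback carries the sulfate as a neutral diester that can be purified on silica before unmasking.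
- From 10, 2,2,2-trichloroethyl chlorosulfate (NEt3, 4-(dimethylamino)pyridine, THF, 0 °C) would give 2-[4-(tert-butyldimethylsilyloxy)phenyl]-5-hydroxy-4-oxo-4H-chromen-7-yl 2,2,2-trichloroethyl sulfate F6.
- KHF2 in MeOH would remove silicon to give 5-hydroxy-2-(4-hydroxyphenyl)-4-oxo-4H-chromen-7-yl 2,2,2-trichloroethyl sulfate F7.
- Reductive removal of the trichloroethyl group (Zn, HCO2NH4, MeOH, 25 °C) and cold acidification would arrive at 12.

## Further compounds

F1 | step 4 | 1-[2,4-bis(benzyloxy)-6-hydroxyphenyl]-3-[4-(tert-butyldimethylsilyloxy)phenyl]propane-1,3-dione | CC(C)(C)[Si](C)(C)Oc1ccc(cc1)C(=O)CC(=O)c1c(O)cc(OCc2ccccc2)cc1OCc1ccccc1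
F2 | step 3 | 5,7-bis(benzyloxy)-2-[(Z)-2-iodoethenyl]-4H-chromen-4-one | I/C=C\c1cc(=O)c2c(OCc3ccccc3)cc(OCc3ccccc3)cc2o1
F3 | step 2 | ethyl 4-[2,4-bis(benzyloxy)-6-hydroxyphenyl]-2,4-dioxobutanoate | CCOC(=O)C(=O)CC(=O)c1c(O)cc(OCc2ccccc2)cc1OCc1ccccc1
F4 | step 2 | ethyl 5,7-bis(benzyloxy)-4-oxo-4H-chromene-2-carboxylate | CCOC(=O)c1cc(=O)c2c(OCc3ccccc3)cc(OCc3ccccc3)cc2o1
F5 | step 2 | 5,7-bis(benzyloxy)-2-(hydroxymethyl)-4H-chromen-4-one | OCc1cc(=O)c2c(OCc3ccccc3)cc(OCc3ccccc3)cc2o1
F6 | step 6 | 2-[4-(tert-butyldimethylsilyloxy)phenyl]-5-hydroxy-4-oxo-4H-chromen-7-yl 2,2,2-trichloroethyl sulfate | CC(C)(C)[Si](C)(C)Oc1ccc(cc1)-c1cc(=O)c2c(O)cc(OS(=O)(=O)OCC(Cl)(Cl)Cl)cc2o1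
F7 | step 6 | 5-hydroxy-2-(4-hydroxyphenyl)-4-oxo-4H-chromen-7-yl 2,2,2-trichloroethyl sulfate | O=c1cc(-c2ccc(O)cc2)oc2cc(OS(=O)(=O)OCC(Cl)(Cl)Cl)cc(O)c12
A1 | alternative 1 | 2-(4-benzyloxyphenyl)-5,7-dihydroxychromen-4-one | O=c1cc(-c2ccc(OCc3ccccc3)cc2)oc2cc(O)cc(O)c12
A2 | alternative 1 | methyl 4-[6-(4-benzyloxyphenyl)-4-oxo-4H-pyran-2-yl]-3-oxobutanoate | COC(=O)CC(=O)Cc1cc(=O)cc(o1)-c1ccc(OCc2ccccc2)cc1
A3 | alternative 2 | 7-ethoxy-5-hydroxy-2-(4-methoxyphenyl)chromen-4-one | CCOc1cc(O)c2c(c1)oc(cc2=O)-c1ccc(OC)cc1
A4 | alternative 2 | 2-(2-diazoacetyl)-6-(4-methoxyphenyl)-4H-pyran-4-one | [N-]=[N+]=CC(=O)c1cc(=O)cc(o1)-c1ccc(OC)cc1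
A5 | alternative 2 | ethoxyacetylene | C#COCC
A6 | alternative 2 | apigenin (5,7-dihydroxy-2-(4-hydroxyphenyl)chromen-4-one) | O=c1cc(-c2ccc(O)cc2)oc2cc(O)cc(O)c12
A7 | alternative 3 | 5,7-dimethoxy-2-(4-methoxyphenyl)chromen-4-one | COc1ccc(cc1)-c1cc(=O)c2c(OC)cc(OC)cc2o1
A8 | alternative 3 | 2-iodo-3,5-dimethoxyphenol | COc1cc(O)c(I)c(OC)c1
A9 | alternative 3 | 4-ethynylanisole | C#Cc1ccc(OC)cc1
A10 | alternative 3 | carbon monoxide | [C-]#[O+]
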